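## Analysis of the target

Bisoflavolin K (19) is made of two isoflavone (3-aryl-4H-chromen-4-one) units joined by a diaryl ether. The chlorine-free unit has benzo ring A with a hydroxyl at C7, pyranone ring C and aryl ring B. Ring B carries a hydroxyl at C4′ and, at C3′, the ether oxygen. That oxygen is bonded to the para carbon of ring E, a 1,4-phenylene that is also the 3-aryl group of the second unit, whose pyranone is ring F and whose benzo ring D carries a hydroxyl at C7 and chlorine at C8. There is no stereocentre and the molecule is achiral, so the task is one of connectivity and order of events only. The sensitive sites are the three phenols, the aryl chloride flanked by two oxygens on ring D, and C2 of each pyranone, which is opened by hydroxide, alkoxide or strong carbon nucleophiles. The difficulty is that two nearly identical heterocycles must be grown one after the other from one unsymmetrical diaryl ether without confusing the halves, with chlorine ending at C8 and not C6. The strategy rests on C2 of ring C: it is a lone CH between O1 and the aryl-bearing C3, so it can enter as the carbonyl carbon of a formate on the ring A oxygen and be joined to C3 by a phosphorus ylide.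

## Retrosynthetic reasoning

**19 to 18.** The last cut removes the two O-methyl groups at C7 of ring A and C4′ of ring B. Methyl ethers are the only phenol protection that survives ylide chemistry, hot Lewis acid and protic acid alike. Their cleavage by a boron Lewis acid touches neither the diaryl ether nor the chloride, so 19 comes from 18.

**18 to 15 and 16, through 17.** Ring F is opened at C2 (a one-carbon unit between the ring oxygen and the benzylic carbon) and then at the aryl ketone bond to ring D. That leads to the arylacetic acid 15 and 2-chlororesorcinol 16, with deoxybenzoin 17 in between. The cut is made here because 16 is bought with the chlorine already between the two oxygens. Its only doubly activated positions are equivalent, so acylation can give only the 3-chloro-2,4-dihydroxyphenyl ketone and the halogen must end at C8. Doing this late keeps the free phenols and the base-sensitive chlorinated chromone away from all ylide and base chemistry.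

**15 to 14.** The acid is carried as its tert-butyl ester 14. This is the device that keeps the two halves apart: the carbon that will become C3 of ring F sits at the acid oxidation level but is masked, while the carbon that becomes C3 of ring C is handled at the benzyl level.

**14 to 13, the key disconnection.** The C2=C3 bond of ring C is cut by a retro-Wittig operation, giving the keto-stabilised ylide 13 whose ring A oxygen bears a formyl group. This differs from the usual one-carbon condensation on a deoxybenzoin: the ring closes at carbon, without acid or base, expelling phosphorus as its oxide. The tert-butyl arylacetate, which would not survive a Lewis-acid closure and could be enolised in a basic one, is therefore never at risk. The forward reaction must make the ylide carbon attack the formate carbonyl faster than the formyl group is lost.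

**13 to 12.** The O–CHO bond is cut. The formate is the most labile group of the whole route, so it is put on immediately before use, onto the chelated phenol of hydroxy keto ylide 12.

**12 to 7 and 9, through 10 and 11.** The C3–C4 bond is cut as the C-acylation of benzylic ylide 10 (from phosphonium salt 7) by the silylated salicylate 9. The silyl group hides the phenol proton during acylation and leaves on methanolysis of 11. Ring A is thus bought complete as methyl ester 8, and the acylation uses only one equivalent of the valuable ylide, because the alkoxide leaving group doubles as the base.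

**7 to 5, 4, and then 2 and 3.** The phosphonium salt comes from benzylic alcohol 5 through bromide 6, and 5 from aldehyde 4. The diaryl ether C–O bond of 4 is cut between the phenol oxygen of isovanillin 3 and the brominated carbon of 2, the tert-butyl ester of 4-bromophenylacetic acid 1. Isovanillin already has the 3-oxygen, the 4-methoxy group and the one-carbon handle of ring B in the right places, so no regiochemical question arises in the copper-mediated coupling.

## Alternatives that were turned down

**Alternative 1: carbene-catalysed benzoin closure of C3–C4.** The C3–C4 bond of ring C is disconnected. Keto aldehyde A2, a 2-(phenacyloxy)benzaldehyde, would be treated with an N-heterocyclic carbene catalyst. The acyl anion equivalent formed at the aldehyde adds to the tethered aryl ketone and gives the 3-aryl-3-hydroxychroman-4-one A1 as a racemate.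
- For it: the reaction class is well established, runs with a catalyst under mild conditions and produces no stoichiometric phosphorus waste. On atom economy it is clearly stronger than the chosen route.
- Against it: A1 contains a quaternary carbinol stereocentre that the achiral target does not need, and a separate dehydration must then erase it to create C2=C3. Tertiary α-hydroxy ketones of this kind can undergo retro-benzoin cleavage instead. A1 also already carries the chlorinated chromone, whose electrophilic C2 is exposed to the nucleophilic carbene and its base. A2 needs a phenacyl halide made by α-halogenation in the presence of three electron-rich rings.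
- Comparison: benzoin closure plus dehydration is two operations, the same count as formylation plus Wittig closure, so nothing is saved. The chosen route offers the correct oxidation level directly and keeps the sensitive chlorinated ring out of the flask until the end.

**Alternative 2: photochemical Wolff rearrangement and electrocyclisation to form ring A.** Ring A itself is disconnected, with the C6–C7 bond formed last. Irradiation of diazo ketone A4 turns the diazoacetyl group into a ketene unit, which closes with the pyranone double bond and the vinyl group in a six-electron electrocyclisation; tautomerisation gives the 7-hydroxy isoflavone A3.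
- For it: the phenol at C7 appears unprotected and its position is fixed by the pericyclic cascade. On that point it is stronger than the chosen route, which carries a methyl ether to the end.
- Against it: A4 is a 2,3,5-trisubstituted 4-pyranone. The 3-aryl pyranone must be made first, which is the same C2/C3 problem in another guise, and then vinyl and diazoacetyl groups must be installed. The 4-pyranone chromophore has photochemistry of its own, and the ketene unit can be trapped by any nucleophile present. The side chain of A3 is at the alcohol oxidation level, so a deprotection and two oxidations are needed before the second half can be started.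
- Comparison: the chosen route buys ring A as 8 and needs a single acid treatment of 14 to release the arylacetic acid. The saving of one demethylation in the alternative is worth little, since one final ether cleavage serves both methyl groups.

**Alternative 3: cycloaddition of a chlorinated oxygenated diene to build ring D.** The bonds C4a–C5 and C8–C8a of the chlorinated unit are disconnected. Diene A6 would add to the sulfinyl-activated C5=C6 bond of pyranone A7, and expulsion of the sulfinyl and methoxy groups would aromatise the new ring to A5, which is the same structure as 18.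
- For it: the sequence is convergent and the diene polarity places chlorine and hydroxyl correctly. It is the stronger design if analogues with other substituents on ring D were wanted.
- Against it: A6 is a hydrolytically fragile silyl enol ether whose terminal chlorine lowers its reactivity. The C5=C6 bond of a 4-pyranone is a vinylogous ester and a poor dienophile even with the sulfinyl group. A7 has to be built as a 3,5-disubstituted pyranone on the finished first isoflavone in several steps.
- Comparison: the chosen route reaches the same compound 18 from 15 and commercial 16 in one flask, with the chlorine position guaranteed by the symmetry of 16.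

Key step: step 8

## Route

Remark: the target is achiral, so no step has to set or preserve a stereocentre; acetic formic anhydride is taken as a reagent prepared beforehand from acetic anhydride and formic acid.

Step 1
Reactants: 1 4-bromophenylacetic acid
Product: 2 tert-butyl 2-(4-bromophenyl)acetate
Conditions: tert-butyl 2,2,2-trichloroacetimidate (2 equiv), BF3·OEt2 (cat.), CH2Cl2/cyclohexane, rt
Reagents that add atoms: tert-butyl 2,2,2-trichloroacetimidate, CC(C)(C)OC(=N)C(Cl)(Cl)Cl
Why: Acid-catalysed O-alkylation of the carboxylic acid by the trichloroacetimidate (tert-butyl cation transfer) esterifies without touching the aryl bromide; the tert-butyl ester resists the bases and the ylide of later steps and falls to acid in step 9.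

Step 2
Reactants: 2 tert-butyl 2-(4-bromophenyl)acetate; 3 isovanillin (3-hydroxy-4-methoxybenzaldehyde)
Product: 4 tert-butyl 2-[4-(5-formyl-2-methoxyphenoxy)phenyl]acetate
Conditions: CuI (10 mol %), N,N-dimethylglycine hydrochloride (30 mol %), Cs2CO3 (2 equiv), 1,4-dioxane, 90 °C, Ar
Reagents that add atoms: none
Why: Copper-catalysed Ullmann-type diaryl ether coupling of a phenoxide with an aryl bromide; the phenol of 3 is meta to the aldehyde and so remains a good nucleophile, and carbonate is too weak a base to enolise the hindered tert-butyl arylacetate to a harmful extent.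

Step 3
Reactants: 4 tert-butyl 2-[4-(5-formyl-2-methoxyphenoxy)phenyl]acetate
Product: 5 tert-butyl 2-{4-[5-(hydroxymethyl)-2-methoxyphenoxy]phenyl}acetate
Conditions: NaBH4, MeOH/THF, 0 °C
Reagents that add atoms: none
Why: Borohydride reduction of an aryl aldehyde is fast at 0 °C and leaves the tert-butyl ester and the diaryl ether untouched.

Step 4
Reactants: 5 tert-butyl 2-{4-[5-(hydroxymethyl)-2-methoxyphenoxy]phenyl}acetate
Product: 7 {3-[4-(2-tert-butoxy-2-oxoethyl)phenoxy]-4-methoxybenzyl}triphenylphosphonium bromide, via benzylic bromide 6 (not isolated)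
Conditions: CBr4 (1.2 equiv), PPh3 (1.2 equiv), CH2Cl2, 0 °C; solvent changed to toluene, PPh3 (1.1 equiv), 80 °C; salt filtered off
Reagents that add atoms: carbon tetrabromide, BrC(Br)(Br)Br; triphenylphosphine, c1ccc(cc1)P(c1ccccc1)c1ccccc1
Why: Appel bromination under neutral conditions gives the 4-methoxybenzyl-type bromide, which is too labile to store and is quaternised at once by SN2 attack of the phosphine; the salt precipitates from toluene and is thereby freed of the phosphine oxide.

Step 5
Reactants: 8 methyl 2-hydroxy-4-methoxybenzoate
Product: 9 methyl 4-methoxy-2-(trimethylsilyloxy)benzoate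
Conditions: (Me3Si)2NH (0.7 equiv), Me3SiCl (cat.), neat, 110 °C; distilled and used at once
Reagents that add atoms: hexamethyldisilazane, C[Si](C)(C)N[Si](C)(C)C
Why: Silylation of the chelated phenol by the disilazane masks the only acidic proton of the acyl donor, which would otherwise quench the ylide in step 6.

Step 6
Reactants: 7 {3-[4-(2-tert-butoxy-2-oxoethyl)phenoxy]-4-methoxybenzyl}triphenylphosphonium bromide; 9 methyl 4-methoxy-2-(trimethylsilyloxy)benzoate
Product: 12 tert-butyl 2-[4-(5-{2-(2-hydroxy-4-methoxyphenyl)-2-oxo-1-(triphenylphosphoranylidene)ethyl}-2-methoxyphenoxy)phenyl]acetate, via benzylic ylide 10 (not isolated), via silylated keto ylide 11 (not isolated)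
Conditions: NaN(SiMe3)2 (1.0 equiv), THF, −78 to 0 °C; 9 (1.3 equiv), 0 °C to reflux; then MeOH, K2CO3 (cat.), rt
Reagents that add atoms: none
Why: C-Acylation of a semi-stabilised phosphorus ylide by an ester: the amide base removes the benzylic proton of 7 (far more acidic than the arylacetate CH2), ylide 10 adds to the ester carbonyl of 9, and the expelled methoxide takes the α-proton of the keto phosphonium ion, so one equivalent of ylide suffices and keto ylide 11 results; methanol then cleaves the labile aryl silyl ether to the chelated phenol 12.

Step 7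
Reactants: 12 tert-butyl 2-[4-(5-{2-(2-hydroxy-4-methoxyphenyl)-2-oxo-1-(triphenylphosphoranylidene)ethyl}-2-methoxyphenoxy)phenyl]acetate
Product: 13 tert-butyl 2-[4-(5-{2-[2-(formyloxy)-4-methoxyphenyl]-2-oxo-1-(triphenylphosphoranylidene)ethyl}-2-methoxyphenoxy)phenyl]acetate
Conditions: AcOCHO (2 equiv), pyridine (3 equiv), CH2Cl2, −20 to 0 °C; volatiles removed in vacuo below 10 °C with toluene, crude product used directly
Reagents that add atoms: acetic formic anhydride, CC(=O)OC=O
Why: O-Formylation of a phenol by the mixed anhydride, which transfers its formyl group because that carbonyl is the less hindered and more electrophilic one; the ylide carbon has no hydrogen and cannot be acylated irreversibly, pyridine is too weak a base to decarbonylate the aryl formate, and the cold non-aqueous isolation avoids hydrolysis.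

Step 8
Reactants: 13 tert-butyl 2-[4-(5-{2-[2-(formyloxy)-4-methoxyphenyl]-2-oxo-1-(triphenylphosphoranylidene)ethyl}-2-methoxyphenoxy)phenyl]acetate
Product: 14 tert-butyl 2-{4-[2-methoxy-5-(7-methoxy-4-oxo-4H-chromen-3-yl)phenoxy]phenyl}acetate
Conditions: dry toluene (0.01 M), 4 Å molecular sieves, 100 °C, Ar
Reagents that add atoms: none
Why: Intramolecular Wittig olefination of an ester carbonyl: the ylide carbon (future C3) adds to the formyl carbon (future C2) held ortho to it on ring A, and the oxaphosphetane undergoes cycloreversion with loss of the phosphine oxide to leave the C2=C3 enol ether double bond of the pyranone. The closest known reaction type is the ring closure of O-acyl (2-hydroxyaroyl)methylene phosphoranes to chromones, the formate being the acyl group that leaves C2 unsubstituted. Ring C closes in a 6-exo-trig mode, the attacked C=O lying outside the ring that forms. No stereocentre is created and the geometry of the new double bond is fixed by the ring. The step needs chemoselectivity for the formate over the tert-butyl ester and the ylide's own ketone, which is secured because a formate is the most electrophilic of esters and the only carbonyl the ylide carbon can reach through a six-membered transition state. It also needs olefination to outrun loss of the formyl group, which high dilution, exclusion of water and the absence of any amine base (which would decarbonylate an aryl formate) are meant to ensure. Because the ring is closed at carbon under neutral conditions, the tert-butyl arylacetate that seeds the chlorinated half stays intact.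

Step 9
Reactants: 14 tert-butyl 2-{4-[2-methoxy-5-(7-methoxy-4-oxo-4H-chromen-3-yl)phenoxy]phenyl}acetate
Product: 15 2-{4-[2-methoxy-5-(7-methoxy-4-oxo-4H-chromen-3-yl)phenoxy]phenyl}acetic acid
Conditions: CF3CO2H/CH2Cl2 (1:3), 0 °C to rt
Reagents that add atoms: none
Why: Acidolysis of the tert-butyl ester (alkyl–oxygen cleavage with loss of isobutene) frees the arylacetic acid; methyl ethers, diaryl ether and chromone are inert to trifluoroacetic acid at room temperature.

Step 10
Reactants: 15 2-{4-[2-methoxy-5-(7-methoxy-4-oxo-4H-chromen-3-yl)phenoxy]phenyl}acetic acid; 16 2-chlororesorcinol (2-chlorobenzene-1,3-diol)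
Product: 18 8-chloro-7-hydroxy-3-{4-[2-methoxy-5-(7-methoxy-4-oxo-4H-chromen-3-yl)phenoxy]phenyl}-4H-chromen-4-one, via deoxybenzoin 17 (not isolated)
Conditions: 16 (1.5 equiv), BF3·OEt2 (neat), 85 °C; cooled, DMF, then MeSO2Cl, 70 °C; aq. NaOAc work-up
Reagents that add atoms: N,N-dimethylformamide, CN(C)C=O
Why: Friedel–Crafts acylation of the phenol by the arylacetic acid in the boron trifluoride medium occurs at C4 of 16, the only position activated by both hydroxyl groups, which places chlorine between the two oxygens; the Vilsmeier-type reagent from DMF and the sulfonyl chloride then formylates the activated methylene of 17 and the ortho hydroxyl closes ring F with loss of dimethylamine, the second hydroxyl needing no protection.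

Step 11
Reactants: 18 8-chloro-7-hydroxy-3-{4-[2-methoxy-5-(7-methoxy-4-oxo-4H-chromen-3-yl)phenoxy]phenyl}-4H-chromen-4-one
Product: 19 bisoflavolin K, 8-chloro-7-hydroxy-3-{4-[2-hydroxy-5-(7-hydroxy-4-oxo-4H-chromen-3-yl)phenoxy]phenyl}-4H-chromen-4-one
Conditions: BBr3 (10 equiv), CH2Cl2, −78 °C to rt; then MeOH, H2O
Reagents that add atoms: none
Why: Lewis-acid cleavage of the two aryl methyl ethers by BBr3 (bromide attack on the O-methyl group of the boron-complexed ether); diaryl ether, aryl chloride and both chromones do not react under these conditions.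

## Compound list

1 | 4-bromophenylacetic acid | OC(=O)Cc1ccc(Br)cc1 | starting material
2 | tert-butyl 2-(4-bromophenyl)acetate | CC(C)(C)OC(=O)Cc1ccc(Br)cc1 | intermediate
3 | isovanillin (3-hydroxy-4-methoxybenzaldehyde) | COc1ccc(C=O)cc1O | starting material
4 | tert-butyl 2-[4-(5-formyl-2-methoxyphenoxy)phenyl]acetate | COc1ccc(C=O)cc1Oc1ccc(CC(=O)OC(C)(C)C)cc1 | intermediate
5 | tert-butyl 2-{4-[5-(hydroxymethyl)-2-methoxyphenoxy]phenyl}acetate | COc1ccc(CO)cc1Oc1ccc(CC(=O)OC(C)(C)C)cc1 | intermediate
6 | tert-butyl 2-{4-[5-(bromomethyl)-2-methoxyphenoxy]phenyl}acetate | COc1ccc(CBr)cc1Oc1ccc(CC(=O)OC(C)(C)C)cc1 | intermediate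
7 | {3-[4-(2-tert-butoxy-2-oxoethyl)phenoxy]-4-methoxybenzyl}triphenylphosphonium bromide | COc1ccc(C[P+](c2ccccc2)(c2ccccc2)c2ccccc2)cc1Oc1ccc(CC(=O)OC(C)(C)C)cc1.[Br-] | intermediate
8 | methyl 2-hydroxy-4-methoxybenzoate | COC(=O)c1ccc(OC)cc1O | starting material
9 | methyl 4-methoxy-2-(trimethylsilyloxy)benzoate | COC(=O)c1ccc(OC)cc1O[Si](C)(C)C | intermediate
10 | tert-butyl 2-(4-{2-methoxy-5-[(triphenylphosphoranylidene)methyl]phenoxy}phenyl)acetate | COc1ccc(C=P(c2ccccc2)(c2ccccc2)c2ccccc2)cc1Oc1ccc(CC(=O)OC(C)(C)C)cc1 | intermediate
11 | tert-butyl 2-[4-(2-methoxy-5-{2-[4-methoxy-2-(trimethylsilyloxy)phenyl]-2-oxo-1-(triphenylphosphoranylidene)ethyl}phenoxy)phenyl]acetate | COc1ccc(C(=O)C(=P(c2ccccc2)(c2ccccc2)c2ccccc2)c2ccc(OC)c(Oc3ccc(CC(=O)OC(C)(C)C)cc3)c2)c(O[Si](C)(C)C)c1 | intermediate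
12 | tert-butyl 2-[4-(5-{2-(2-hydroxy-4-methoxyphenyl)-2-oxo-1-(triphenylphosphoranylidene)ethyl}-2-methoxyphenoxy)phenyl]acetate | COc1ccc(C(=O)C(=P(c2ccccc2)(c2ccccc2)c2ccccc2)c2ccc(OC)c(Oc3ccc(CC(=O)OC(C)(C)C)cc3)c2)c(O)c1 | intermediate
13 | tert-butyl 2-[4-(5-{2-[2-(formyloxy)-4-methoxyphenyl]-2-oxo-1-(triphenylphosphoranylidene)ethyl}-2-methoxyphenoxy)phenyl]acetate | O=COc1cc(OC)ccc1C(=O)C(=P(c1ccccc1)(c1ccccc1)c1ccccc1)c1ccc(OC)c(Oc2ccc(CC(=O)OC(C)(C)C)cc2)c1 | intermediate
14 | tert-butyl 2-{4-[2-methoxy-5-(7-methoxy-4-oxo-4H-chromen-3-yl)phenoxy]phenyl}acetate | O=c1c(-c2ccc(OC)c(Oc3ccc(CC(=O)OC(C)(C)C)cc3)c2)coc2cc(OC)ccc12 | intermediate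
15 | 2-{4-[2-methoxy-5-(7-methoxy-4-oxo-4H-chromen-3-yl)phenoxy]phenyl}acetic acid | O=c1c(-c2ccc(OC)c(Oc3ccc(CC(=O)O)cc3)c2)coc2cc(OC)ccc12 | intermediate
16 | 2-chlororesorcinol (2-chlorobenzene-1,3-diol) | Oc1cccc(O)c1Cl | starting material
17 | 3-{3-[4-(2-(3-chloro-2,4-dihydroxyphenyl)-2-oxoethyl)phenoxy]-4-methoxyphenyl}-7-methoxy-4H-chromen-4-one | O=c1c(-c2ccc(OC)c(Oc3ccc(CC(=O)c4ccc(O)c(Cl)c4O)cc3)c2)coc2cc(OC)ccc12 | intermediate
18 | 8-chloro-7-hydroxy-3-{4-[2-methoxy-5-(7-methoxy-4-oxo-4H-chromen-3-yl)phenoxy]phenyl}-4H-chromen-4-one | O=c1c(-c2ccc(OC)c(Oc3ccc(-c4coc5c(Cl)c(O)ccc5c4=O)cc3)c2)coc2cc(OC)ccc12 | intermediate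
19 | bisoflavolin K, 8-chloro-7-hydroxy-3-{4-[2-hydroxy-5-(7-hydroxy-4-oxo-4H-chromen-3-yl)phenoxy]phenyl}-4H-chromen-4-one | O=c1c(-c2ccc(O)c(Oc3ccc(-c4coc5c(Cl)c(O)ccc5c4=O)cc3)c2)coc2cc(O)ccc12 | target

## Step count and risk

Total step count: 11. Longest linear sequence: 10 steps (steps 1 to 4 and 6 to 11); step 5 is a one-step side branch.

**Step 8 (key step).** The most likely failure is loss of the formyl group, by hydrolysis through traces of water or by transfer to another molecule, outrunning the slow addition of a doubly stabilised, hindered ylide carbon to the ester carbonyl. Fallback, from 12 and returning at 14: the phosphorus is removed reductively with Zn in AcOH, which is known for acyl phosphoranes, to give the deoxybenzoin tert-butyl 2-{4-[5-(2-(2-hydroxy-4-methoxyphenyl)-2-oxoethyl)-2-methoxyphenoxy]phenyl}acetate F1. Ring C is then closed by condensation with N,N-dimethylformamide dimethyl acetal in toluene at 80 °C (enaminone formation and cyclisation onto the phenol), neutral conditions that spare the tert-butyl ester, giving 14.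

**Step 6.** The likely failures are incomplete acylation, because a semi-stabilised ylide adds slowly to an electron-rich, ortho-substituted methyl ester, and premature loss of the silyl group, after which the phenol proton quenches the ylide. Fallback, from 7 and 8 and returning at 12:
- 8 is saponified (LiOH, aqueous THF) to 2-hydroxy-4-methoxybenzoic acid F2.
- F2 is silylated twice (tert-butyldimethylsilyl chloride, imidazole, DMF) to tert-butyldimethylsilyl 2-(tert-butyldimethylsilyloxy)-4-methoxybenzoate F3.
- Oxalyl chloride with catalytic DMF converts the silyl ester directly into 2-(tert-butyldimethylsilyloxy)-4-methoxybenzoyl chloride F4.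
- F4 is added at −78 °C to two equivalents of ylide 10. This gives the silyl-protected keto ylide tert-butyl 2-[4-(5-{2-[2-(tert-butyldimethylsilyloxy)-4-methoxyphenyl]-2-oxo-1-(triphenylphosphoranylidene)ethyl}-2-methoxyphenoxy)phenyl]acetate F5. The second equivalent of ylide acts as the base and is recovered for re-use as {3-[4-(2-tert-butoxy-2-oxoethyl)phenoxy]-4-methoxybenzyl}triphenylphosphonium chloride F6.
- Bu4NF in THF at 0 °C then frees the phenol and gives 12.

**Step 7.** The likely failures are competing transfer of the acetyl group of the mixed anhydride, loss of the formyl group during isolation, or ring closure already in the cold, so that the formate is not obtained as a defined intermediate. Fallback, from 7 (as ylide 10) and the acid F2 described above, returning at 13: the formate is carried in on the acyl donor. F2 is O-formylated with acetic formic anhydride to 2-(formyloxy)-4-methoxybenzoic acid F7, which can be purified by crystallisation. F7 is converted with tert-butyldimethylsilyl chloride and Et3N into tert-butyldimethylsilyl 2-(formyloxy)-4-methoxybenzoate F8. One equivalent of ylide 10 is then acylated by the silyl ester carbonyl in THF, the silanolate taking the α-proton, to give 13 directly. This variant has its own selectivity question between the silyl ester and the formate, and is therefore held in reserve.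

**Step 10.** The likely failures are acylation at the wrong nucleophile and incomplete ring closure in the one-flask sequence. The chlorine lowers the reactivity of 16, so the activated acid may attack the electron-rich rings of a second molecule of 15. Fallback, from 15 and returning at 19:
- 15 is activated as its mixed anhydride ((CF3CO)2O, H3PO4 cat.) and used to acylate commercial 2-chloro-1,3-dimethoxybenzene (COc1cccc(OC)c1Cl), taken in large excess. This gives 3-{3-[4-(2-(3-chloro-2,4-dimethoxyphenyl)-2-oxoethyl)phenoxy]-4-methoxyphenyl}-7-methoxy-4H-chromen-4-one F9.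
- BCl3 in CH2Cl2 at 0 °C removes only the methyl group ortho to the ketone, by chelation, giving 3-{3-[4-(2-(3-chloro-2-hydroxy-4-methoxyphenyl)-2-oxoethyl)phenoxy]-4-methoxyphenyl}-7-methoxy-4H-chromen-4-one F10.
- N,N-Dimethylformamide dimethyl acetal closes ring F to 8-chloro-7-methoxy-3-{4-[2-methoxy-5-(7-methoxy-4-oxo-4H-chromen-3-yl)phenoxy]phenyl}-4H-chromen-4-one F11.
- BBr3 as in step 11 removes all three methyl groups and gives 19.

## Further compounds

F1 | step 8 | tert-butyl 2-{4-[5-(2-(2-hydroxy-4-methoxyphenyl)-2-oxoethyl)-2-methoxyphenoxy]phenyl}acetate | COc1ccc(C(=O)Cc2ccc(OC)c(Oc3ccc(CC(=O)OC(C)(C)C)cc3)c2)c(O)c1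
F2 | step 6 | 2-hydroxy-4-methoxybenzoic acid | COc1ccc(C(=O)O)c(O)c1
F3 | step 6 | tert-butyldimethylsilyl 2-(tert-butyldimethylsilyloxy)-4-methoxybenzoate | COc1ccc(C(=O)O[Si](C)(C)C(C)(C)C)c(O[Si](C)(C)C(C)(C)C)c1
F4 | step 6 | 2-(tert-butyldimethylsilyloxy)-4-methoxybenzoyl chloride | COc1ccc(C(Cl)=O)c(O[Si](C)(C)C(C)(C)C)c1
F5 | step 6 | tert-butyl 2-[4-(5-{2-[2-(tert-butyldimethylsilyloxy)-4-methoxyphenyl]-2-oxo-1-(triphenylphosphoranylidene)ethyl}-2-methoxyphenoxy)phenyl]acetate | COc1ccc(C(=O)C(=P(c2ccccc2)(c2ccccc2)c2ccccc2)c2ccc(OC)c(Oc3ccc(CC(=O)OC(C)(C)C)cc3)c2)c(O[Si](C)(C)C(C)(C)C)c1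
F6 | step 6 | {3-[4-(2-tert-butoxy-2-oxoethyl)phenoxy]-4-methoxybenzyl}triphenylphosphonium chloride | COc1ccc(C[P+](c2ccccc2)(c2ccccc2)c2ccccc2)cc1Oc1ccc(CC(=O)OC(C)(C)C)cc1.[Cl-]
F7 | step 7 | 2-(formyloxy)-4-methoxybenzoic acid | O=COc1cc(OC)ccc1C(=O)O
F8 | step 7 | tert-butyldimethylsilyl 2-(formyloxy)-4-methoxybenzoate | O=COc1cc(OC)ccc1C(=O)O[Si](C)(C)C(C)(C)C
F9 | step 10 | 3-{3-[4-(2-(3-chloro-2,4-dimethoxyphenyl)-2-oxoethyl)phenoxy]-4-methoxyphenyl}-7-methoxy-4H-chromen-4-one | O=c1c(-c2ccc(OC)c(Oc3ccc(CC(=O)c4ccc(OC)c(Cl)c4OC)cc3)c2)coc2cc(OC)ccc12
F10 | step 10 | 3-{3-[4-(2-(3-chloro-2-hydroxy-4-methoxyphenyl)-2-oxoethyl)phenoxy]-4-methoxyphenyl}-7-methoxy-4H-chromen-4-one | O=c1c(-c2ccc(OC)c(Oc3ccc(CC(=O)c4ccc(OC)c(Cl)c4O)cc3)c2)coc2cc(OC)ccc12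
F11 | step 10 | 8-chloro-7-methoxy-3-{4-[2-methoxy-5-(7-methoxy-4-oxo-4H-chromen-3-yl)phenoxy]phenyl}-4H-chromen-4-one | O=c1c(-c2ccc(OC)c(Oc3ccc(-c4coc5c(Cl)c(OC)ccc5c4=O)cc3)c2)coc2cc(OC)ccc12
A1 | alternative 1 | rac-(3R)-3-{3-[4-(8-chloro-7-methoxy-4-oxo-4H-chromen-3-yl)phenoxy]-4-methoxyphenyl}-3-hydroxy-7-methoxychroman-4-one (racemate, 3R enantiomer drawn) | COc1ccc2c(c1)OC[C@](O)(c1ccc(OC)c(Oc3ccc(-c4coc5c(Cl)c(OC)ccc5c4=O)cc3)c1)C2=O
A2 | alternative 1 | 2-(2-{3-[4-(8-chloro-7-methoxy-4-oxo-4H-chromen-3-yl)phenoxy]-4-methoxyphenyl}-2-oxoethoxy)-4-methoxybenzaldehyde | COc1ccc(C=O)c(OCC(=O)c2ccc(OC)c(Oc3ccc(-c4coc5c(Cl)c(OC)ccc5c4=O)cc3)c2)c1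
A3 | alternative 2 | 3-(3-{4-[2-(tert-butyldimethylsilyloxy)ethyl]phenoxy}-4-methoxyphenyl)-7-hydroxy-4H-chromen-4-one | O=c1c(-c2ccc(OC)c(Oc3ccc(CCO[Si](C)(C)C(C)(C)C)cc3)c2)coc2cc(O)ccc12
A4 | alternative 2 | 2-(2-diazoacetyl)-3-ethenyl-5-(3-{4-[2-(tert-butyldimethylsilyloxy)ethyl]phenoxy}-4-methoxyphenyl)-4H-pyran-4-one | [N-]=[N+]=CC(=O)c1occ(-c2ccc(OC)c(Oc3ccc(CCO[Si](C)(C)C(C)(C)C)cc3)c2)c(=O)c1C=C
A5 | alternative 3 | 8-chloro-7-hydroxy-3-{4-[2-methoxy-5-(7-methoxy-4-oxo-4H-chromen-3-yl)phenoxy]phenyl}-4H-chromen-4-one (identical with 18) | O=c1c(-c2ccc(OC)c(Oc3ccc(-c4coc5c(Cl)c(O)ccc5c4=O)cc3)c2)coc2cc(OC)ccc12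
A6 | alternative 3 | (1E,3Z)-4-chloro-1-methoxy-3-(trimethylsilyloxy)buta-1,3-diene | CO/C=C/C(O[Si](C)(C)C)=C/Cl
A7 | alternative 3 | 7-methoxy-3-{4-methoxy-3-[4-(5-(4-methylbenzenesulfinyl)-4-oxo-4H-pyran-3-yl)phenoxy]phenyl}-4H-chromen-4-one (racemic at sulfur) | O=c1c(-c2ccc(OC)c(Oc3ccc(-c4cocc(S(=O)c5ccc(C)cc5)c4=O)cc3)c2)coc2cc(OC)ccc12
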